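**Strategy.** Eriolangin is read as a cyclohexene (ring A: C3a, C4, C5, C6, C7, C7a) cis-fused to an α-methylene-γ-butyrolactone (ring B: O1, C2, C3, C3a, C7a). The lactone carbonyl C2 is treated as carbon monoxide, O1–C7a as a former aldehyde and C3a–C3(=CH2) as a former terminal allene. A molybdenum-mediated hetero-Pauson–Khand (2+2+1) cyclocarbonylation of an acyclic allenyl aldehyde therefore closes both rings at once, forming C3a–C7a, C3–C2 and O1–C2 and setting C3a and C7a from the C4 angelate centre. The precursor is an (E)-tetrasubstituted alkene carrying CH2CHO and the allenyl carbinol angelate cis, built from (S)-citronellic acid through a Z-enol triflate and a B-alkyl Suzuki coupling.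

Key step: step 15

Remark: atom labels follow the 3-methylene-hexahydrobenzofuran-2(3H)-one numbering (O1, C2, C3, C3a, C4 to C7, C7a). TBS = tert-butyldimethylsilyl, PMB = 4-methoxybenzyl, THP = tetrahydropyran-2-yl. Compounds 19 to 22 and F6 are mixtures at the THP acetal carbon, which is removed in step 11.

Step 1
Reactants: 1 (S)-citronellic acid; 2 N,O-dimethylhydroxylamine hydrochloride
Product: 4 Weinreb amide (3S)-N-methoxy-N,3,7-trimethyloct-6-enamide, via acyl imidazolide 3 (not isolated)
Conditions: 1,1'-carbonyldiimidazole, CH2Cl2, rt; then 2, rt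
Reagents that add atoms: none
Why: Acyl imidazolide formation followed by aminolysis is a standard Weinreb amide synthesis that leaves the remote stereocentre and the trisubstituted alkene untouched.

Step 2
Reactants: 4 Weinreb amide
Product: 6 (3S)-6-hydroxy-N-methoxy-N,3-dimethylhexanamide, via aldehyde 5 (not isolated)
Conditions: O3, CH2Cl2/MeOH, −78 °C; then NaBH4, −78 °C to 0 °C
Reagents that add atoms: ozone [O-][O+]=O
Why: Ozonolysis cleaves the only alkene and in-flask NaBH4 reduction of the aldehyde should give the primary alcohol, the Weinreb amide being inert to NaBH4 at low temperature.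

Step 3
Reactants: 6 primary alcohol
Product: 7 (3S)-6-(TBSO)-N-methoxy-N,3-dimethylhexanamide
Conditions: TBSCl, imidazole, DMF, rt
Reagents that add atoms: tert-butyldimethylsilyl chloride C[Si](C)(Cl)C(C)(C)C
Why: Standard silylation of a primary alcohol.

Step 4
Reactants: 7 silyl ether amide; 8 (tert-butyldimethylsilyloxy)acetaldehyde
Product: 10 aldol adduct 4-(TBSO)-3-hydroxy-N-methoxy-N-methyl-2-[(2S)-5-(TBSO)pentan-2-yl]butanamide (diastereomer mixture at C2 and C3), via lithium enolate 9 (not isolated)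
Conditions: LDA, THF, −78 °C; then 8, −78 °C; aq. NH4Cl
Reagents that add atoms: none
Why: Aldol addition of the lithium amide enolate to the unhindered aldehyde should proceed cleanly, and both new stereocentres are erased in steps 5 and 6 so their configuration is irrelevant.

Step 5
Reactants: 10 aldol adduct
Product: 11 β-keto amide 4-(TBSO)-N-methoxy-N-methyl-3-oxo-2-[(2S)-5-(TBSO)pentan-2-yl]butanamide (C2 epimers)
Conditions: Dess–Martin periodinane, CH2Cl2, rt
Reagents that add atoms: none
Why: Dess–Martin oxidation converts the secondary alcohol to the ketone under non-basic conditions that do not touch the silyl ethers.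

Step 6
Reactants: 11 β-keto amide
Product: 13 (2Z)-enol triflate (2Z)-1-(TBSO)-4-[methoxy(methyl)amino]-4-oxo-3-[(2S)-5-(TBSO)pentan-2-yl]but-2-en-2-yl trifluoromethanesulfonate, via sodium enolate 12 (not isolated)
Conditions: NaH, THF, 0 °C; then PhNTf2, 0 °C to rt
Reagents that add atoms: N-phenylbis(trifluoromethanesulfonimide) O=S(=O)(N(c1ccccc1)S(=O)(=O)C(F)(F)F)C(F)(F)F
Why: Deprotonation of the 1,3-dicarbonyl C–H gives the sodium-chelated Z-enolate in which both oxygens bind the cation, so O-triflation should fix the triflate cis to the amide carbonyl.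

Step 7
Reactants: 14 4-methoxybenzyl alcohol; 15 vinyl acetate
Product: 16 4-methoxybenzyl vinyl ether
Conditions: [Ir(cod)Cl]2 (cat.), Na2CO3, toluene, 100 °C
Reagents that add atoms: none
Why: Iridium-catalysed transfer vinylation of an alcohol from vinyl acetate is an established route to alkyl vinyl ethers.

Step 8
Reactants: 13 enol triflate; 16 4-methoxybenzyl vinyl ether
Product: 18 (2E)-N-methoxy-5-(4-methoxybenzyloxy)-N-methyl-3-[(TBSO)methyl]-2-[(2S)-5-(TBSO)pentan-2-yl]pent-2-enamide, via alkylborane 17 (not isolated)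
Conditions: 16, 9-BBN, THF, rt; then 13, Pd(dppf)Cl2 (cat.), aq. K3PO4, DMF, 50 °C
Reagents that add atoms: none
Why: Anti-Markovnikov hydroboration of the vinyl ether gives a primary β-alkoxyalkylborane that should undergo B-alkyl Suzuki–Miyaura coupling with the enol triflate with retention of alkene geometry, placing the two-carbon arm cis to the amide.

Step 9
Reactants: 18 enamide; 19 2-(prop-2-yn-1-yloxy)tetrahydro-2H-pyran
Product: 21 ynone (5E)-8-(4-methoxybenzyloxy)-1-(THP-oxy)-6-[(TBSO)methyl]-5-[(2S)-5-(TBSO)pentan-2-yl]oct-5-en-2-yn-4-one, via lithium acetylide 20 (not isolated)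
Conditions: 19, n-BuLi, THF, −78 °C; then 18, −78 °C to −20 °C; AcOH quench at −78 °C
Reagents that add atoms: none
Why: Lithium acetylides add once to Weinreb amides through a stable chelated tetrahedral intermediate, and the cold acidic quench should prevent conjugate addition of the liberated hydroxylamine to the ynone.

Step 10
Reactants: 21 ynone
Product: 22 propargylic alcohol (4S,5E)-8-(4-methoxybenzyloxy)-1-(THP-oxy)-6-[(TBSO)methyl]-5-[(2S)-5-(TBSO)pentan-2-yl]oct-5-en-2-yn-4-ol
Conditions: (R)-2-methyl-CBS-oxazaborolidine, BH3·SMe2, THF, −40 °C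
Reagents that add atoms: none
Why: In this Corey–Bakshi–Shibata reduction the bulky tetrasubstituted alkenyl group acts as the large and the alkynyl group as the small substituent, so the (R)-oxazaborolidine should deliver hydride to give the (S)-carbinol (C4 of the target).

Step 11
Reactants: 22 propargylic alcohol
Product: 23 allenol (4S,5E)-8-(4-methoxybenzyloxy)-6-[(TBSO)methyl]-5-[(2S)-5-(TBSO)pentan-2-yl]octa-1,2,5-trien-4-ol
Conditions: LiAlH4, Et2O, 0 °C to reflux
Reagents that add atoms: none
Why: Alkoxide-directed trans-hydroalumination puts hydride on the proximal and aluminium on the distal alkyne carbon, and 1,2-elimination of the THP-oxy group (SN2′ reduction) should give the terminal allene without touching the carbinol centre.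

Step 12
Reactants: 23 allenol; 24 angelic acid
Product: 26 angelate (4S,5E)-8-(4-methoxybenzyloxy)-6-[(TBSO)methyl]-5-[(2S)-5-(TBSO)pentan-2-yl]octa-1,2,5-trien-4-yl (Z)-2-methylbut-2-enoate, via mixed anhydride 25 (not isolated)
Conditions: 24, 2,4,6-trichlorobenzoyl chloride, Et3N, toluene, rt; then 23, toluene, 75 °C
Reagents that add atoms: none
Why: Yamaguchi esterification through the mixed anhydride without a nucleophilic catalyst is the usual way to make angelates without Z-to-E isomerisation to the tiglate.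

Step 13
Reactants: 26 PMB ether
Product: 27 primary alcohol (4S,5E)-8-hydroxy-6-[(TBSO)methyl]-5-[(2S)-5-(TBSO)pentan-2-yl]octa-1,2,5-trien-4-yl (Z)-2-methylbut-2-enoate
Conditions: DDQ, CH2Cl2/pH 7 buffer, 0 °C
Reagents that add atoms: none
Why: Oxidative cleavage of the PMB ether by DDQ under buffered conditions is orthogonal to the silyl ethers, the ester and the allene.

Step 14
Reactants: 27 primary alcohol
Product: 28 allenyl aldehyde (4S,5E)-8-oxo-6-[(TBSO)methyl]-5-[(2S)-5-(TBSO)pentan-2-yl]octa-1,2,5-trien-4-yl (Z)-2-methylbut-2-enoate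
Conditions: Dess–Martin periodinane, NaHCO3, CH2Cl2, 0 °C; crude product used at once
Reagents that add atoms: none
Why: Buffered Dess–Martin oxidation gives the β,γ-unsaturated aldehyde under neutral conditions that should avoid migration of the tetrasubstituted alkene into conjugation.

Step 15
Reactants: 28 allenyl aldehyde
Product: 29 bis-TBS eriolangin (3aR,4S,7aR)-3-methylene-2-oxo-6-[(TBSO)methyl]-5-[(2S)-5-(TBSO)pentan-2-yl]-2,3,3a,4,7,7a-hexahydrobenzofuran-4-yl (Z)-2-methylbut-2-enoate
Conditions: Mo(CO)6, DMSO, toluene, 100 °C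
Reagents that add atoms: molybdenum hexacarbonyl Mo(CO)6 (one CO ligand is incorporated) [C-]#[O+].[C-]#[O+].[C-]#[O+].[C-]#[O+].[C-]#[O+].[C-]#[O+].[Mo]
Why: DMSO-promoted loss of CO from Mo(CO)6 gives a zerovalent molybdenum fragment that binds the aldehyde C=O and the internal (C3a=C3) π-bond of the allene, oxidative cyclisation forms the C3a–C7a bond and an oxamolybdacyclopentane, and CO insertion into the Mo–C3 bond (C3–C2) followed by C–O reductive elimination (O1–C2) releases the lactone. The closest known reaction type is the hetero-Pauson–Khand (2+2+1) cyclocarbonylation of allenyl aldehydes to α-methylene-γ-butyrolactones. Ring A is closed in a 6-exo sense by attack of the aldehyde carbon on the proximal allene carbon, the distal π-bond remaining as the exocyclic methylene, and ring B is the five-membered ring assembled by the (2+2+1) event from C3a=C3, C7a=O1 and CO. The cis fusion at C3a/C7a follows from the five-membered metallacycle fused to the forming six-membered ring, and the allene face is chosen by the existing C4 centre: A(1,2) strain with the C5 side chain places the angelate pseudoaxial and the metal-bearing C3 takes the opposite, anti position, so that H3a ends cis and C3 trans to the angelate. The step needs chemoselectivity for the internal over the terminal allene π-bond (secured by six- versus seven-membered ring formation), pre-organisation of the reacting termini (secured by the E-tetrasubstituted alkene that holds CH2CHO and the allenyl carbinol cis) and survival of the non-conjugated aldehyde and the allenylic angelate, which is the accepted risk.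

Step 16
Reactants: 29 bis-TBS eriolangin
Product: 30 eriolangin
Conditions: HF·pyridine, pyridine, THF, 0 °C to rt
Reagents that add atoms: none
Why: Buffered fluoride should cleave both primary TBS ethers while the angelate and the α-methylene lactone tolerate the mildly acidic medium.

**Compound list**

1 | (S)-citronellic acid, (3S)-3,7-dimethyloct-6-enoic acid | OC(=O)C[C@@H](C)CCC=C(C)C | starting material
2 | N,O-dimethylhydroxylamine hydrochloride | CNOC.Cl | starting material
3 | 1-[(3S)-3,7-dimethyloct-6-enoyl]imidazole (not isolated) | O=C(C[C@@H](C)CCC=C(C)C)n1ccnc1 | intermediate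
4 | (3S)-N-methoxy-N,3,7-trimethyloct-6-enamide | CON(C)C(=O)C[C@@H](C)CCC=C(C)C | intermediate
5 | (3S)-N-methoxy-N,3-dimethyl-6-oxohexanamide (not isolated) | CON(C)C(=O)C[C@@H](C)CCC=O | intermediate
6 | (3S)-6-hydroxy-N-methoxy-N,3-dimethylhexanamide | CON(C)C(=O)C[C@@H](C)CCCO | intermediate
7 | (3S)-6-(TBSO)-N-methoxy-N,3-dimethylhexanamide | CON(C)C(=O)C[C@@H](C)CCCO[Si](C)(C)C(C)(C)C | intermediate
8 | (tert-butyldimethylsilyloxy)acetaldehyde | O=CCO[Si](C)(C)C(C)(C)C | starting material
9 | lithium enolate of 7 (not isolated) | [Li]OC(=C[C@@H](C)CCCO[Si](C)(C)C(C)(C)C)N(C)OC | intermediate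
10 | aldol adduct, 4-(TBSO)-3-hydroxy-N-methoxy-N-methyl-2-[(2S)-5-(TBSO)pentan-2-yl]butanamide, diastereomer mixture | CON(C)C(=O)C([C@@H](C)CCCO[Si](C)(C)C(C)(C)C)C(O)CO[Si](C)(C)C(C)(C)C | intermediate
11 | β-keto amide, 4-(TBSO)-N-methoxy-N-methyl-3-oxo-2-[(2S)-5-(TBSO)pentan-2-yl]butanamide | CON(C)C(=O)C([C@@H](C)CCCO[Si](C)(C)C(C)(C)C)C(=O)CO[Si](C)(C)C(C)(C)C | intermediate
12 | sodium Z-enolate of 11 (not isolated) | CON(C)C(=O)/C([C@@H](C)CCCO[Si](C)(C)C(C)(C)C)=C(\O[Na])CO[Si](C)(C)C(C)(C)C | intermediate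
13 | (2Z)-enol triflate of 11, triflate cis to the amide carbonyl | CON(C)C(=O)/C([C@@H](C)CCCO[Si](C)(C)C(C)(C)C)=C(\OS(=O)(=O)C(F)(F)F)CO[Si](C)(C)C(C)(C)C | intermediate
14 | 4-methoxybenzyl alcohol | COc1ccc(CO)cc1 | starting material
15 | vinyl acetate | CC(=O)OC=C | starting material
16 | 4-methoxybenzyl vinyl ether | COc1ccc(COC=C)cc1 | intermediate
17 | 9-[2-(4-methoxybenzyloxy)ethyl]-9-borabicyclo[3.3.1]nonane (not isolated) | COc1ccc(COCCB2C3CCCC2CCC3)cc1 | intermediate
18 | (2E)-N-methoxy-5-(4-methoxybenzyloxy)-N-methyl-3-[(TBSO)methyl]-2-[(2S)-5-(TBSO)pentan-2-yl]pent-2-enamide, CH2CH2OPMB cis to the amide | CON(C)C(=O)/C([C@@H](C)CCCO[Si](C)(C)C(C)(C)C)=C(\CCOCc1ccc(OC)cc1)CO[Si](C)(C)C(C)(C)C | intermediate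
19 | 2-(prop-2-yn-1-yloxy)tetrahydro-2H-pyran | C#CCOC1CCCCO1 | starting material
20 | lithium acetylide of 19 (not isolated) | [Li]C#CCOC1CCCCO1 | intermediate
21 | ynone, (5E)-8-(4-methoxybenzyloxy)-1-(THP-oxy)-6-[(TBSO)methyl]-5-[(2S)-5-(TBSO)pentan-2-yl]oct-5-en-2-yn-4-one | O=C(C#CCOC1CCCCO1)/C([C@@H](C)CCCO[Si](C)(C)C(C)(C)C)=C(\CCOCc1ccc(OC)cc1)CO[Si](C)(C)C(C)(C)C | intermediate
22 | (4S,5E)-propargylic alcohol from 21 | O[C@@H](C#CCOC1CCCCO1)/C([C@@H](C)CCCO[Si](C)(C)C(C)(C)C)=C(\CCOCc1ccc(OC)cc1)CO[Si](C)(C)C(C)(C)C | intermediate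
23 | allenol, (4S,5E)-8-(4-methoxybenzyloxy)-6-[(TBSO)methyl]-5-[(2S)-5-(TBSO)pentan-2-yl]octa-1,2,5-trien-4-ol | O[C@@H](C=C=C)/C([C@@H](C)CCCO[Si](C)(C)C(C)(C)C)=C(\CCOCc1ccc(OC)cc1)CO[Si](C)(C)C(C)(C)C | intermediate
24 | angelic acid, (Z)-2-methylbut-2-enoic acid | C/C=C(/C)C(=O)O | starting material
25 | angelic 2,4,6-trichlorobenzoic anhydride (not isolated) | C/C=C(/C)C(=O)OC(=O)c1c(Cl)cc(Cl)cc1Cl | intermediate
26 | (4S,5E)-angelate of 23 | C/C=C(/C)C(=O)O[C@@H](C=C=C)/C([C@@H](C)CCCO[Si](C)(C)C(C)(C)C)=C(\CCOCc1ccc(OC)cc1)CO[Si](C)(C)C(C)(C)C | intermediate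
27 | (4S,5E)-8-hydroxy-6-[(TBSO)methyl]-5-[(2S)-5-(TBSO)pentan-2-yl]octa-1,2,5-trien-4-yl (Z)-2-methylbut-2-enoate | C/C=C(/C)C(=O)O[C@@H](C=C=C)/C([C@@H](C)CCCO[Si](C)(C)C(C)(C)C)=C(\CCO)CO[Si](C)(C)C(C)(C)C | intermediate
28 | (4S,5E)-8-oxo-6-[(TBSO)methyl]-5-[(2S)-5-(TBSO)pentan-2-yl]octa-1,2,5-trien-4-yl (Z)-2-methylbut-2-enoate | C/C=C(/C)C(=O)O[C@@H](C=C=C)/C([C@@H](C)CCCO[Si](C)(C)C(C)(C)C)=C(\CC=O)CO[Si](C)(C)C(C)(C)C | intermediate
29 | bis-TBS eriolangin, (3aR,4S,7aR), cis-fused lactone, angelate trans to C3 | C=C1C(=O)O[C@@H]2CC(CO[Si](C)(C)C(C)(C)C)=C([C@@H](C)CCCO[Si](C)(C)C(C)(C)C)[C@@H](OC(=O)/C(C)=C\C)[C@H]12 | intermediate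
30 | eriolangin, (3aR,4S,7aR)-6-(hydroxymethyl)-5-[(2S)-5-hydroxypentan-2-yl]-3-methylene-2-oxo-2,3,3a,4,7,7a-hexahydrobenzofuran-4-yl (Z)-2-methylbut-2-enoate | C=C1C(=O)O[C@@H]2CC(CO)=C([C@@H](C)CCCO)[C@@H](OC(=O)/C(C)=C\C)[C@H]12 | target

**Step count.** Total: 16 steps. Longest linear sequence: 15 steps (steps 1 to 6 and 8 to 16, from (S)-citronellic acid); step 7 is a one-step side branch.

**Steps most likely to fail**

Step 15 (key step). Three processes may defeat it: migration of the C5=C6 alkene into conjugation with the aldehyde before cyclisation, ionisation of the allenylic angelate by the low-valent metal, and poor facial selectivity with respect to C4. The fallback builds the two bonds stepwise and sets out from 28. A [Pd(C3H5)Cl]2-catalysed silastannylative cyclisation with Me3Si–SnBu3 (THF, rt) should add the silyl group to the central allene carbon and the resulting allyl unit to the aldehyde, giving the cis-cyclohexenol vinylsilane F1. Iododesilylation with N-iodosuccinimide in MeCN should give the vinyl iodide F2. Carbonylative lactonisation of F2 (Pd(PPh3)4, CO, Et3N, MeCN, 60 °C) forms the C3–C2 and O1–C2 bonds and returns to the route at 29.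

Step 8. β-Alkoxide elimination from the borate (loss of the two-carbon unit) or slow transmetalation at the congested vinylpalladium centre with competing triflate hydrolysis may occur. The fallback sets out from 13. Stille coupling with tributyl(vinyl)stannane (Pd(PPh3)4, LiCl, THF, 60 °C) should give the dienamide F3. Chemoselective hydroboration–oxidation of the terminal vinyl group (9-BBN, THF; then NaBO3) should give the primary alcohol F4. Etherification with 4-methoxybenzyl 2,2,2-trichloroacetimidate and catalytic La(OTf)3 returns to the route at 18.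

Step 9. Addition to the twisted, doubly flanked amide carbonyl may be sluggish, or γ-deprotonation may compete. The fallback sets out from 18. Reduction with i-Bu2AlH (THF, −78 °C) should give the enal F5. Addition of lithium acetylide 20 (THF, −78 °C) should give the propargylic alcohol epimer mixture F6. Oxidation with MnO2 (CH2Cl2, rt) returns to the route at 21, so the carbinol configuration is still set in step 10.

**Further compounds**

F1 | step 15 | cis-cyclohexenol vinylsilane, 5-hydroxy-6-[1-(trimethylsilyl)vinyl]cyclohex-2-enyl angelate with ring substituents and configurations as at C7a, C3a and C4 of 29 | C=C([Si](C)(C)C)[C@@H]1[C@H](O)CC(CO[Si](C)(C)C(C)(C)C)=C([C@@H](C)CCCO[Si](C)(C)C(C)(C)C)[C@H]1OC(=O)/C(C)=C\C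
F2 | step 15 | vinyl iodide, 5-hydroxy-6-(1-iodovinyl)cyclohex-2-enyl angelate with configurations as in F1 | C=C(I)[C@@H]1[C@H](O)CC(CO[Si](C)(C)C(C)(C)C)=C([C@@H](C)CCCO[Si](C)(C)C(C)(C)C)[C@H]1OC(=O)/C(C)=C\C
F3 | step 8 | dienamide, (2E)-N-methoxy-N-methyl-3-[(TBSO)methyl]-2-[(2S)-5-(TBSO)pentan-2-yl]penta-2,4-dienamide | CON(C)C(=O)/C([C@@H](C)CCCO[Si](C)(C)C(C)(C)C)=C(\C=C)CO[Si](C)(C)C(C)(C)C
F4 | step 8 | (2E)-5-hydroxy-N-methoxy-N-methyl-3-[(TBSO)methyl]-2-[(2S)-5-(TBSO)pentan-2-yl]pent-2-enamide | CON(C)C(=O)/C([C@@H](C)CCCO[Si](C)(C)C(C)(C)C)=C(\CCO)CO[Si](C)(C)C(C)(C)C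
F5 | step 9 | enal, (2E)-5-(4-methoxybenzyloxy)-3-[(TBSO)methyl]-2-[(2S)-5-(TBSO)pentan-2-yl]pent-2-enal | O=C/C([C@@H](C)CCCO[Si](C)(C)C(C)(C)C)=C(\CCOCc1ccc(OC)cc1)CO[Si](C)(C)C(C)(C)C
F6 | step 9 | propargylic alcohol as in 22 but as a mixture of both carbinol epimers | OC(C#CCOC1CCCCO1)/C([C@@H](C)CCCO[Si](C)(C)C(C)(C)C)=C(\CCOCc1ccc(OC)cc1)CO[Si](C)(C)C(C)(C)C
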